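## Retrosynthetic overview

1. Target 16 is a (2R,3R)-trans-dihydroflavonol. The C3 hydroxyl is removed first, giving the (2S)-flavanone 13; C2 has the same spatial arrangement in both, and the descriptor changes only because C3 gains an oxygen.
2. Ring C of 13 is opened at C2–C3. C2 carries both the ring oxygen O1 and ring B, so in the open aryl benzyl ether its C–H bond is activated twice towards a carbene on C3 next to the C4 ketone. This leads to diazoketone 11.
3. 11 comes from methyl ketone 8 by detrifluoroacetylative diazo transfer. 8 comes from 2,4,6-trihydroxyacetophenone by O-prenylation at the future C7 oxygen, Mitsunobu benzylation of the future O1 with the vanillin-derived alcohol 6, and silylation of the future C5 oxygen.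
4. Ring order: rings A and B are bought; ring C is the only ring formed (step 7). Both silyl groups leave in the last step.

Key step: step 7

The enantiomer of Rh2(PTTL)4 is chosen to give the (2S) ketone; a trial run settles the choice.

Flavonoid numbering (O1, C2, C3, C4, C4a, C5–C8, C8a; ring B primed) is used for the cyclised compounds.

## Route

Step 1
Reactants: 1 2,4,6-trihydroxyacetophenone; 2 prenyl bromide (1-bromo-3-methylbut-2-ene)
Product: 3 1-[2,6-dihydroxy-4-(3-methylbut-2-enyloxy)phenyl]ethanone
Conditions: K2CO3 (1.0 equiv), 2 (1.0 equiv), acetone, reflux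
Reagents that add atoms: none
Why: Williamson etherification under weak-base control: the C4 hydroxyl, para to the acetyl group, is the most acidic and the only one not held in a hydrogen bond to the carbonyl, so one equivalent of 2 should alkylate it on oxygen in preference to the two chelated ortho hydroxyls and to ring carbon.

Step 2
Reactants: 4 vanillin
Product: 5 3-methoxy-4-(triisopropylsilyloxy)benzaldehyde
Conditions: TIPSCl, imidazole, DMF, rt
Reagents that add atoms: chlorotriisopropylsilane, CC(C)[Si](Cl)(C(C)C)C(C)C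
Why: Phenol silylation with a silyl chloride and imidazole; the aldehyde is inert, and the triisopropylsilyl aryl ether is chosen to survive borohydride, amide bases and the rhodium step.

Step 3
Reactants: 5 3-methoxy-4-(triisopropylsilyloxy)benzaldehyde
Product: 6 [3-methoxy-4-(triisopropylsilyloxy)phenyl]methanol
Conditions: NaBH4, THF/MeOH, 0 °C
Reagents that add atoms: none
Why: Borohydride reduction of an aromatic aldehyde to the benzylic alcohol, which should leave the aryl silyl ether untouched at 0 °C.

Step 4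
Reactants: 3 1-[2,6-dihydroxy-4-(3-methylbut-2-enyloxy)phenyl]ethanone; 6 [3-methoxy-4-(triisopropylsilyloxy)phenyl]methanol
Product: 7 1-[2-hydroxy-6-{[3-methoxy-4-(triisopropylsilyloxy)phenyl]methoxy}-4-(3-methylbut-2-enyloxy)phenyl]ethanone
Conditions: PPh3 (1.2 equiv), DIAD (1.2 equiv), THF, 0 °C to rt
Reagents that add atoms: none
Why: Mitsunobu etherification: the two ortho hydroxyls of 3 are equivalent and acidic enough to protonate the betaine, alcohol 6 is activated as its oxyphosphonium salt, and after the first alkylation the remaining hydroxyl is locked in a hydrogen bond to the ketone, so monoetherification should prevail; this avoids the labile 4-silyloxybenzyl bromide.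

Step 5
Reactants: 7 1-[2-hydroxy-6-{[3-methoxy-4-(triisopropylsilyloxy)phenyl]methoxy}-4-(3-methylbut-2-enyloxy)phenyl]ethanone
Product: 8 1-[2-{[3-methoxy-4-(triisopropylsilyloxy)phenyl]methoxy}-4-(3-methylbut-2-enyloxy)-6-(triisopropylsilyloxy)phenyl]ethanone
Conditions: TIPSOTf (1.2 equiv), 2,6-lutidine, CH2Cl2, 0 °C
Reagents that add atoms: triisopropylsilyl trifluoromethanesulfonate, CC(C)[Si](OS(=O)(=O)C(F)(F)F)(C(C)C)C(C)C
Why: Silylation of the hydrogen-bonded phenol with a silyl triflate and a hindered pyridine base, which overcomes the chelation; the future C5 oxygen thereby loses the O–H bond that would capture the carbene and gains a bulky group without activated C–H bonds that should resist oxygen-to-oxygen migration to the enolates formed in steps 6 and 8.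

Step 6
Reactants: 8 1-[2-{[3-methoxy-4-(triisopropylsilyloxy)phenyl]methoxy}-4-(3-methylbut-2-enyloxy)-6-(triisopropylsilyloxy)phenyl]ethanone
Product: 11 2-diazo-1-[2-{[3-methoxy-4-(triisopropylsilyloxy)phenyl]methoxy}-4-(3-methylbut-2-enyloxy)-6-(triisopropylsilyloxy)phenyl]ethanone, via lithium enolate 9 (not isolated), via trifluoroacetyl ketone 10 (not isolated)
Conditions: LiN(SiMe3)2 (1.1 equiv), THF, −78 °C; CF3CO2CH2CF3 (1.2 equiv), −78 °C; cold 5% aq HCl work-up; then MsN3 (1.5 equiv), Et3N (1.5 equiv), H2O (1 equiv), MeCN, rt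
Reagents that add atoms: methanesulfonyl azide, CS(=O)(=O)N=[N+]=[N-] (the two diazo nitrogens); 2,2,2-trifluoroethyl trifluoroacetate, FC(F)(F)COC(=O)C(F)(F)F (its CF3CO group stands only in 10 and is lost again)
Why: Detrifluoroacetylative diazo transfer: the kinetic lithium enolate 9 of the methyl ketone is trifluoroacetylated to the activated 1,3-diketone 10, whose enolate attacks the sulfonyl azide and then passes the trifluoroacetyl group to the sulfonamide nitrogen, leaving the terminal diazoketone without any carboxylic acid or acid chloride stage that the aryl silyl ethers and the prenyl ether would not tolerate.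

Step 7
Reactants: 11 2-diazo-1-[2-{[3-methoxy-4-(triisopropylsilyloxy)phenyl]methoxy}-4-(3-methylbut-2-enyloxy)-6-(triisopropylsilyloxy)phenyl]ethanone
Product: 13 (2S)-2-[3-methoxy-4-(triisopropylsilyloxy)phenyl]-7-(3-methylbut-2-enyloxy)-5-(triisopropylsilyloxy)chroman-4-one, via rhodium carbene 12 (not isolated)
Conditions: Rh2(PTTL)4 (dirhodium tetrakis[N-phthaloyl-tert-leucinate], 2 mol %; enantiomer chosen for the 2S configuration of 13), CH2Cl2, 0 °C, slow addition of 11
Reagents that add atoms: none
Why: Loss of N2 from 11 at an axial site of the divalent rhodium dimer gives the electrophilic acyl carbene 12 at C3, which takes up the hydride-like C–H bond of the O1–CH2 group through a three-centre transition state and forms C2–C3 as the catalyst departs. The closest known reaction type is the chiral dirhodium carboxylate-catalysed C–H insertion of ortho-alkoxyaryl diazoketones to chroman-4-ones. Ring C closes as a six-membered ring by 1,6-insertion, the carbene carbon and the reacting carbon being linked through C4, C4a, C8a and O1. C2 is the only new stereocenter and is set by the catalyst, whose phthalimido walls around the rhodium site distinguish the two enantiotopic benzylic hydrogens. The step needs C–H insertion to win over oxonium ylide formation at O1 with [1,2]-benzyl shift and over attack at the C5 oxygen. O1 is a weak nucleophile because its lone pair is delocalised into the acyl-bearing ring A, the C2–H bond is activated by both O1 and the electron-rich ring B, the C5 oxygen is shielded by the triisopropylsilyl group whose C–H bonds lie at seven-ring distance or beyond, and the prenyl alkene sits para to the acyl group and cannot reach the carbene.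

Step 8
Reactants: 13 (2S)-2-[3-methoxy-4-(triisopropylsilyloxy)phenyl]-7-(3-methylbut-2-enyloxy)-5-(triisopropylsilyloxy)chroman-4-one
Product: 15 (2R,3R)-3-hydroxy-2-[3-methoxy-4-(triisopropylsilyloxy)phenyl]-7-(3-methylbut-2-enyloxy)-5-(triisopropylsilyloxy)chroman-4-one, via potassium enolate 14 (not isolated)
Conditions: KN(SiMe3)2 (1.2 equiv), THF, −78 °C; 2-(phenylsulfonyl)-3-phenyloxaziridine (1.3 equiv), −78 °C; AcOH quench at −78 °C
Reagents that add atoms: 2-(phenylsulfonyl)-3-phenyloxaziridine (Davis reagent), O=S(=O)(N1OC1c1ccccc1)c1ccccc1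
Why: Enolate hydroxylation with an N-sulfonyloxaziridine (Davis oxidation): the C3 potassium enolate 14 has its ring C2–O1 bond poorly aligned with the enolate π system and so should resist β-elimination in the cold, the oxaziridine delivers oxygen to C3 from the face opposite the C2 aryl group and so sets the 2,3-trans (3R) centre, and the prenyl alkene does not react with this reagent at −78 °C.

Step 9
Reactants: 15 (2R,3R)-3-hydroxy-2-[3-methoxy-4-(triisopropylsilyloxy)phenyl]-7-(3-methylbut-2-enyloxy)-5-(triisopropylsilyloxy)chroman-4-one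
Product: 16 (2R,3R)-3,5-dihydroxy-2-(4-hydroxy-3-methoxyphenyl)-7-(3-methylbut-2-enyloxy)chroman-4-one
Conditions: Bu4NF (2.5 equiv), AcOH (3 equiv), THF, 0 °C
Reagents that add atoms: none
Why: Fluoride cleavage of the two phenolic triisopropylsilyl ethers, with acetic acid buffering the phenoxides so that neither ring opening at C2–O1 through the 4'-phenoxide nor epimerisation at C3 should occur; the prenyl ether, the ketol and both stereocenters are left unchanged.

## Compound list

1 | 2,4,6-trihydroxyacetophenone | CC(=O)c1c(O)cc(O)cc1O | starting material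
2 | prenyl bromide (1-bromo-3-methylbut-2-ene) | CC(C)=CCBr | starting material
3 | 1-[2,6-dihydroxy-4-(3-methylbut-2-enyloxy)phenyl]ethanone | CC(=O)c1c(O)cc(OCC=C(C)C)cc1O | intermediate
4 | vanillin (4-hydroxy-3-methoxybenzaldehyde) | COc1cc(C=O)ccc1O | starting material
5 | 3-methoxy-4-(triisopropylsilyloxy)benzaldehyde | COc1cc(C=O)ccc1O[Si](C(C)C)(C(C)C)C(C)C | intermediate
6 | [3-methoxy-4-(triisopropylsilyloxy)phenyl]methanol | COc1cc(CO)ccc1O[Si](C(C)C)(C(C)C)C(C)C | intermediate
7 | 1-[2-hydroxy-6-{[3-methoxy-4-(triisopropylsilyloxy)phenyl]methoxy}-4-(3-methylbut-2-enyloxy)phenyl]ethanone | CC(=O)c1c(O)cc(OCC=C(C)C)cc1OCc1ccc(O[Si](C(C)C)(C(C)C)C(C)C)c(OC)c1 | intermediate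
8 | 1-[2-{[3-methoxy-4-(triisopropylsilyloxy)phenyl]methoxy}-4-(3-methylbut-2-enyloxy)-6-(triisopropylsilyloxy)phenyl]ethanone | CC(=O)c1c(OCc2ccc(O[Si](C(C)C)(C(C)C)C(C)C)c(OC)c2)cc(OCC=C(C)C)cc1O[Si](C(C)C)(C(C)C)C(C)C | intermediate
9 | lithium enolate of 8 (lithium 1-arylethenolate) | [Li+].[O-]C(=C)c1c(OCc2ccc(O[Si](C(C)C)(C(C)C)C(C)C)c(OC)c2)cc(OCC=C(C)C)cc1O[Si](C(C)C)(C(C)C)C(C)C | intermediate
10 | 4,4,4-trifluoro-1-[2-{[3-methoxy-4-(triisopropylsilyloxy)phenyl]methoxy}-4-(3-methylbut-2-enyloxy)-6-(triisopropylsilyloxy)phenyl]butane-1,3-dione | O=C(CC(=O)C(F)(F)F)c1c(OCc2ccc(O[Si](C(C)C)(C(C)C)C(C)C)c(OC)c2)cc(OCC=C(C)C)cc1O[Si](C(C)C)(C(C)C)C(C)C | intermediate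
11 | 2-diazo-1-[2-{[3-methoxy-4-(triisopropylsilyloxy)phenyl]methoxy}-4-(3-methylbut-2-enyloxy)-6-(triisopropylsilyloxy)phenyl]ethanone | [N-]=[N+]=CC(=O)c1c(OCc2ccc(O[Si](C(C)C)(C(C)C)C(C)C)c(OC)c2)cc(OCC=C(C)C)cc1O[Si](C(C)C)(C(C)C)C(C)C | intermediate
12 | rhodium carbene from 11 (carbene carbon bound at an axial site of Rh2(PTTL)4; the carboxylate ligands and second rhodium are not drawn) | [Rh]=CC(=O)c1c(OCc2ccc(O[Si](C(C)C)(C(C)C)C(C)C)c(OC)c2)cc(OCC=C(C)C)cc1O[Si](C(C)C)(C(C)C)C(C)C | intermediate
13 | (2S)-2-[3-methoxy-4-(triisopropylsilyloxy)phenyl]-7-(3-methylbut-2-enyloxy)-5-(triisopropylsilyloxy)chroman-4-one | COc1cc([C@H]2Oc3cc(OCC=C(C)C)cc(O[Si](C(C)C)(C(C)C)C(C)C)c3C(=O)C2)ccc1O[Si](C(C)C)(C(C)C)C(C)C | intermediate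
14 | potassium (2S)-2-[3-methoxy-4-(triisopropylsilyloxy)phenyl]-7-(3-methylbut-2-enyloxy)-5-(triisopropylsilyloxy)-2H-chromen-4-olate | COc1cc([C@H]2Oc3cc(OCC=C(C)C)cc(O[Si](C(C)C)(C(C)C)C(C)C)c3C([O-])=C2)ccc1O[Si](C(C)C)(C(C)C)C(C)C.[K+] | intermediate
15 | (2R,3R)-3-hydroxy-2-[3-methoxy-4-(triisopropylsilyloxy)phenyl]-7-(3-methylbut-2-enyloxy)-5-(triisopropylsilyloxy)chroman-4-one | COc1cc([C@H]2Oc3cc(OCC=C(C)C)cc(O[Si](C(C)C)(C(C)C)C(C)C)c3C(=O)[C@@H]2O)ccc1O[Si](C(C)C)(C(C)C)C(C)C | intermediate
16 | (2R,3R)-3,5-dihydroxy-2-(4-hydroxy-3-methoxyphenyl)-7-(3-methylbut-2-enyloxy)chroman-4-one | COc1cc([C@H]2Oc3cc(OCC=C(C)C)cc(O)c3C(=O)[C@@H]2O)ccc1O | target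

## Summary

Total step count: 9.
Longest linear sequence: 8 steps (4 to 16 through steps 2, 3, 4, 5, 6, 7, 8 and 9).

Steps most likely to fail:

**Step 7.** The carbene may be captured by O1 to give an oxonium ylide that contracts by [1,2]-benzyl shift, or the insertion may proceed with too little enantioselectivity. The fallback forms the C2–aryl bond instead of C2–C3, by asymmetric 1,4-addition of an arylboron reagent to a chromone. It sets out from 3, which is condensed with N,N-dimethylformamide dimethyl acetal (toluene, 80 °C) to the enaminone (E)-3-(dimethylamino)-1-[2,6-dihydroxy-4-(3-methylbut-2-enyloxy)phenyl]prop-2-en-1-one F1. Dilute aqueous HCl in CH2Cl2 closes it, with loss of dimethylamine, to 5-hydroxy-7-(3-methylbut-2-enyloxy)chromen-4-one F2, and TIPSOTf with 2,6-lutidine gives 7-(3-methylbut-2-enyloxy)-5-(triisopropylsilyloxy)chromen-4-one F3. Commercial 2-methoxy-4-(4,4,5,5-tetramethyl-1,3,2-dioxaborolan-2-yl)phenol is silylated (TIPSCl, imidazole, DMF) to 2-[3-methoxy-4-(triisopropylsilyloxy)phenyl]-4,4,5,5-tetramethyl-1,3,2-dioxaborolane F4. Addition of F4 to F3 with [RhCl(C2H4)2]2 (monovalent rhodium), an electron-poor atropisomeric bisphosphine of the MeO-BIPHEP family and substoichiometric aqueous KOH in toluene at room temperature should give 13, where the route is rejoined before step 8. The ligand antipode is chosen for the (2S) product.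

**Step 8.** The C3 enolate may expel the O1 aryloxide (ring opening to the chalcone phenoxide, which would erase C2), or the C5 silyl group may migrate to the enolate oxygen. The fallback avoids any free enolate and sets out from 13. Soft enolisation (TMSOTf, Et3N, CH2Cl2, 0 °C) should give the silyl enol ether (2S)-2-[3-methoxy-4-(triisopropylsilyloxy)phenyl]-7-(3-methylbut-2-enyloxy)-5-(triisopropylsilyloxy)-4-(trimethylsilyloxy)-2H-chromene F5. Rubottom oxidation with dimethyldioxirane (1.0 equiv, acetone/CH2Cl2, −78 °C) is expected to react at the electron-rich enol ether before the prenyl alkene and from the face away from the C2 aryl group, giving the C3–C4 silyloxy epoxide of F5 with its oxygen anti to ring B F6. Work-up with dilute aqueous citric acid in THF opens F6 and removes the trimethylsilyl group to give 15, where the route is rejoined before step 9.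

**Step 6.** The lithium enolate next to the ortho silyl ether may suffer oxygen-to-oxygen silyl migration, or trifluoroacetylation of the hindered 2,6-disubstituted aryl ketone may be incomplete. The fallback builds the diazo group from a bromoketone and sets out from 8. Soft enolisation (TMSOTf, Et3N, CH2Cl2, 0 °C) should give the silyl enol ether [1-(2-{[3-methoxy-4-(triisopropylsilyloxy)phenyl]methoxy}-4-(3-methylbut-2-enyloxy)-6-(triisopropylsilyloxy)phenyl)ethenyloxy]trimethylsilane F7. N-Bromosuccinimide in THF at −78 °C should convert it into 2-bromo-1-[2-{[3-methoxy-4-(triisopropylsilyloxy)phenyl]methoxy}-4-(3-methylbut-2-enyloxy)-6-(triisopropylsilyloxy)phenyl]ethanone F8. N,N'-Ditosylhydrazine and DBU in THF at 0 °C then give, by N-alkylation and twofold loss of sulfinate, diazoketone 11, where the route is rejoined before step 7.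

## Further compounds

F1 | step 7 | (E)-3-(dimethylamino)-1-[2,6-dihydroxy-4-(3-methylbut-2-enyloxy)phenyl]prop-2-en-1-one | CN(C)/C=C/C(=O)c1c(O)cc(OCC=C(C)C)cc1O
F2 | step 7 | 5-hydroxy-7-(3-methylbut-2-enyloxy)chromen-4-one | O=c1ccoc2cc(OCC=C(C)C)cc(O)c12
F3 | step 7 | 7-(3-methylbut-2-enyloxy)-5-(triisopropylsilyloxy)chromen-4-one | O=c1ccoc2cc(OCC=C(C)C)cc(O[Si](C(C)C)(C(C)C)C(C)C)c12
F4 | step 7 | 2-[3-methoxy-4-(triisopropylsilyloxy)phenyl]-4,4,5,5-tetramethyl-1,3,2-dioxaborolane | COc1cc(B2OC(C)(C)C(C)(C)O2)ccc1O[Si](C(C)C)(C(C)C)C(C)C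
F5 | step 8 | (2S)-2-[3-methoxy-4-(triisopropylsilyloxy)phenyl]-7-(3-methylbut-2-enyloxy)-5-(triisopropylsilyloxy)-4-(trimethylsilyloxy)-2H-chromene | COc1cc([C@H]2Oc3cc(OCC=C(C)C)cc(O[Si](C(C)C)(C(C)C)C(C)C)c3C(O[Si](C)(C)C)=C2)ccc1O[Si](C(C)C)(C(C)C)C(C)C
F6 | step 8 | C3–C4 silyloxy epoxide of F5, oxirane oxygen on the face opposite the C2 aryl group | COc1cc([C@H]2Oc3cc(OCC=C(C)C)cc(O[Si](C(C)C)(C(C)C)C(C)C)c3[C@]4(O[Si](C)(C)C)O[C@H]24)ccc1O[Si](C(C)C)(C(C)C)C(C)C
F7 | step 6 | [1-(2-{[3-methoxy-4-(triisopropylsilyloxy)phenyl]methoxy}-4-(3-methylbut-2-enyloxy)-6-(triisopropylsilyloxy)phenyl)ethenyloxy]trimethylsilane | C=C(O[Si](C)(C)C)c1c(OCc2ccc(O[Si](C(C)C)(C(C)C)C(C)C)c(OC)c2)cc(OCC=C(C)C)cc1O[Si](C(C)C)(C(C)C)C(C)C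
F8 | step 6 | 2-bromo-1-[2-{[3-methoxy-4-(triisopropylsilyloxy)phenyl]methoxy}-4-(3-methylbut-2-enyloxy)-6-(triisopropylsilyloxy)phenyl]ethanone | BrCC(=O)c1c(OCc2ccc(O[Si](C(C)C)(C(C)C)C(C)C)c(OC)c2)cc(OCC=C(C)C)cc1O[Si](C(C)C)(C(C)C)C(C)C
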